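**Retrosynthetic overview**
- Target 14 ← face-selective reduction of the C5 ketone and loss of the aryl MOM group ← keto-chlorohydrin 12 ← anti opening of the 7,8-epoxide 10 by chloride at C8, the way the C–Cl bond is thought to arise in the plant.
- 10 ← hydroxyl-directed epoxidation of allylic alcohol 9 ← CBS reduction of the o-quinone monoketal 8 (the only catalyst-controlled stereocentre; the others are relayed from it).
- 8 ← oxidative dearomatisation of ring A of the 6-hydroxychromone 6.
- 6 ← cyclodehydration of the diarylpentane-1,3-dione 5 ← Claisen condensation of acetophenone 4 with ester 3 (from acid 1).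
- Ring order: aromatic ring A (bought) → pyranone ring → dearomatised ring A → oxirane → oxirane opened.

Assumption: chromone numbering O1, C2, C3, C4, C4a, C5–C8, C8a; the SMILES is read as (5S,6S,7S,8R), with 5-, 6- and 7-OH on one face and 8-Cl on the other.

Abbreviation: R = 2-[4-methoxy-3-(methoxymethoxy)phenyl]ethyl. Descriptor note: 6R in 9–12 and 6S in 13–14 are the same spatial arrangement; the label changes when C5 goes from ketal or ketone to carbinol.

**Step 1**
Reactants: 1 3-(3-hydroxy-4-methoxyphenyl)propanoic acid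
Product: 3 methyl 3-[4-methoxy-3-(methoxymethoxy)phenyl]propanoate, via bis-MOM ester 2 (not isolated)
Conditions: MOMCl (2.4 equiv), i-Pr2NEt, CH2Cl2, 0 °C → rt; then MeOH, K2CO3 (cat.), rt
Reagents that add atoms: chloromethyl methyl ether (COCCl); methanol (CO)
Why: Williamson-type O-alkylation of phenol and carboxylate, then base-catalysed transesterification of the labile acyloxymethyl ester to the methyl ester; the aryl MOM ether shields the electron-rich phenol from the oxidants of steps 3 and 5; no stereocentre.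

**Step 2**
Reactants: 3 methyl 3-[4-methoxy-3-(methoxymethoxy)phenyl]propanoate; 4 1-(2,5-dihydroxyphenyl)ethanone
Product: 6 6-hydroxy-2-R-4H-chromen-4-one, via 1,3-diketone 5 (not isolated)
Conditions: 4, LiN(SiMe3)2 (4.5 equiv), THF, −78 → 0 °C; add 3, 0 °C → rt; then AcOH, 95 °C
Reagents that add atoms: none
Why: Claisen condensation of the acetophenone trianion with the ester gives the diarylpentane-1,3-dione, whose ortho phenol closes the pyranone ring by acid cyclodehydration (classical chromone synthesis, the same closure as in the biogenesis); the aryl MOM ether tolerates hot AcOH; no stereocentre.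

**Step 3**
Reactants: 6 6-hydroxy-2-R-4H-chromen-4-one
Product: 8 5,5-dimethoxy-2-R-4H-chromene-4,6(5H)-dione, via 5-methoxyphenol 7 (not isolated)
Conditions: PhI(OAc)2 (2.2 equiv), MeOH, 0 °C → rt
Reagents that add atoms: methanol (CO)
Why: Proposed new method: two successive phenol oxidations by the trivalent iodine reagent; after O–I ligand exchange MeOH adds at C5, the α-naphthol-like carbon of a 6-hydroxychromone, re-aromatisation gives 7, and the second oxidation adds MeOH ipso to the new OMe; adducts at C8a are mixed ketals that re-ionise in the AcOH released, so the sequence should funnel to 8, which keeps the pyranone conjugation; closest known reactions are 2-naphthol → 1,1-dimethoxynaphthalen-2(1H)-one and 2-methoxyphenols → 6,6-dimethoxycyclohexa-2,4-dienones with PhI(OAc)2/MeOH.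

**Step 4**
Reactants: 8 5,5-dimethoxy-2-R-4H-chromene-4,6(5H)-dione
Product: 9 (6R)-6-hydroxy-5,5-dimethoxy-2-R-5,6-dihydro-4H-chromen-4-one
Conditions: (S)-1-methyl-3,3-diphenyltetrahydro-1H,3H-pyrrolo[1,2-c][1,3,2]oxazaborole (15 mol%), catecholborane (1.5 equiv), toluene/CH2Cl2, −78 °C; MeOH, then aq. NaHCO3
Reagents that add atoms: none
Why: Corey–Bakshi–Shibata reduction, 1,2-selective for the enone; the catalyst binds the C6 carbonyl anti to the quaternary ketal carbon C5 (large group) and delivers hydride to the face that gives the (6R)-alcohol, the stereocentre from which C7, C8 and C5 are later set.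

**Step 5**
Reactants: 9 (6R)-6-hydroxy-5,5-dimethoxy-2-R-5,6-dihydro-4H-chromen-4-one
Product: 10 (6R,7S,8S)-7,8-epoxy-6-hydroxy-5,5-dimethoxy-2-R-5,6,7,8-tetrahydro-4H-chromen-4-one
Conditions: VO(acac)2 (5 mol%), t-BuOOH (1.5 equiv, decane), CH2Cl2, 0 °C → rt
Reagents that add atoms: tert-butyl hydroperoxide (CC(C)(C)OO)
Why: vanadium-catalysed hydroxyl-directed epoxidation (Sharpless–Michaelson); the vanadium-bound C6 alkoxide delivers oxygen to the same face of C7=C8, so the oxirane is cis to 6-OH; the neutral conditions spare the acid-labile allylic ketal, and the pyranone alkene and aryl ethers are not touched.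

**Step 6**
Reactants: 10 (6R,7S,8S)-7,8-epoxy-6-hydroxy-5,5-dimethoxy-2-R-5,6,7,8-tetrahydro-4H-chromen-4-one
Product: 12 (6R,7S,8R)-8-chloro-6,7-dihydroxy-2-R-7,8-dihydro-4H-chromene-4,5(6H)-dione, via chlorohydrin ketal 11 (not isolated)
Conditions: aq. HCl (2 M), THF, 0 °C → rt, 2 h; cold NaHCO3 quench; crude product used at once
Reagents that add atoms: hydrogen chloride (Cl); water (O)
Why: acid-promoted SN2 opening of the epoxide by chloride (Fürst–Plattner trans-diaxial) at C8, the allylic carbon remote from the electron-withdrawing C6–O/C5 ketal, inverts C8 and leaves the C7–O bond, giving 8-Cl trans to 7-OH; the α-hydroxy dimethyl ketal is hydrolysed in the same pot to the C5 ketone (as in Moriarty α-hydroxy ketal unmasking).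

**Step 7**
Reactants: 12 (6R,7S,8R)-8-chloro-6,7-dihydroxy-2-R-7,8-dihydro-4H-chromene-4,5(6H)-dione
Product: 14 (5S,6S,7S,8R)-8-chloro-5,6,7-trihydroxy-2-[2-(3-hydroxy-4-methoxyphenyl)ethyl]-5,6,7,8-tetrahydro-4H-chromen-4-one, via MOM ether 13 (not isolated)
Conditions: LiBH(s-Bu)3 (3.5 equiv), THF, −78 °C; then aq. HCl (3 M), THF, 0 → 40 °C
Reagents that add atoms: none
Why: substrate-controlled ketone reduction with a bulky hydride; the upper face of C5=O is screened by the 6- and 7-oxygens (Felkin-type attack anti to the α-C–O bond, equatorial attack past the axial 7-OH), so hydride enters from the lower face and the 5-OH ends cis to 6-OH (5S); aqueous acid then hydrolyses the aryl MOM acetal.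

**Compound list**
1 | 3-(3-hydroxy-4-methoxyphenyl)propanoic acid | COc1ccc(CCC(=O)O)cc1O | starting material
2 | methoxymethyl 3-[4-methoxy-3-(methoxymethoxy)phenyl]propanoate | COCOC(=O)CCc1ccc(OC)c(OCOC)c1 | intermediate
3 | methyl 3-[4-methoxy-3-(methoxymethoxy)phenyl]propanoate | COC(=O)CCc1ccc(OC)c(OCOC)c1 | intermediate
4 | 1-(2,5-dihydroxyphenyl)ethanone | CC(=O)c1cc(O)ccc1O | starting material
5 | 1-(2,5-dihydroxyphenyl)-5-[4-methoxy-3-(methoxymethoxy)phenyl]pentane-1,3-dione | COCOc1cc(CCC(=O)CC(=O)c2cc(O)ccc2O)ccc1OC | intermediate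
6 | 6-hydroxy-2-{2-[4-methoxy-3-(methoxymethoxy)phenyl]ethyl}-4H-chromen-4-one | COCOc1cc(CCc2cc(=O)c3cc(O)ccc3o2)ccc1OC | intermediate
7 | 6-hydroxy-5-methoxy-2-{2-[4-methoxy-3-(methoxymethoxy)phenyl]ethyl}-4H-chromen-4-one | COCOc1cc(CCc2cc(=O)c3c(OC)c(O)ccc3o2)ccc1OC | intermediate
8 | 5,5-dimethoxy-2-{2-[4-methoxy-3-(methoxymethoxy)phenyl]ethyl}-4H-chromene-4,6(5H)-dione | COCOc1cc(CCc2cc(=O)c3c(o2)C=CC(=O)C3(OC)OC)ccc1OC | intermediate
9 | (6R)-6-hydroxy-5,5-dimethoxy-2-{2-[4-methoxy-3-(methoxymethoxy)phenyl]ethyl}-5,6-dihydro-4H-chromen-4-one | COCOc1cc(CCc2cc(=O)c3c(o2)C=C[C@@H](O)C3(OC)OC)ccc1OC | intermediate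
10 | (6R,7S,8S)-7,8-epoxy-6-hydroxy-5,5-dimethoxy-2-{2-[4-methoxy-3-(methoxymethoxy)phenyl]ethyl}-5,6,7,8-tetrahydro-4H-chromen-4-one (oxirane cis to 6-OH) | COCOc1cc(CCc2cc(=O)c3c(o2)[C@H]4O[C@H]4[C@@H](O)C3(OC)OC)ccc1OC | intermediate
11 | (6R,7S,8R)-8-chloro-6,7-dihydroxy-5,5-dimethoxy-2-{2-[4-methoxy-3-(methoxymethoxy)phenyl]ethyl}-5,6,7,8-tetrahydro-4H-chromen-4-one | COCOc1cc(CCc2cc(=O)c3c(o2)[C@H](Cl)[C@@H](O)[C@@H](O)C3(OC)OC)ccc1OC | intermediate
12 | (6R,7S,8R)-8-chloro-6,7-dihydroxy-2-{2-[4-methoxy-3-(methoxymethoxy)phenyl]ethyl}-7,8-dihydro-4H-chromene-4,5(6H)-dione | COCOc1cc(CCc2cc(=O)c3c(o2)[C@H](Cl)[C@@H](O)[C@@H](O)C3=O)ccc1OC | intermediate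
13 | (5S,6S,7S,8R)-8-chloro-5,6,7-trihydroxy-2-{2-[4-methoxy-3-(methoxymethoxy)phenyl]ethyl}-5,6,7,8-tetrahydro-4H-chromen-4-one | COCOc1cc(CCc2cc(=O)c3c(o2)[C@H](Cl)[C@@H](O)[C@@H](O)[C@H]3O)ccc1OC | intermediate
14 | (5S,6S,7S,8R)-8-chloro-5,6,7-trihydroxy-2-[2-(3-hydroxy-4-methoxyphenyl)ethyl]-5,6,7,8-tetrahydro-4H-chromen-4-one | COc1ccc(CCc2cc(=O)c3c(o2)[C@H](Cl)[C@@H](O)[C@@H](O)[C@H]3O)cc1O | target

**Step count and risks**
Total steps: 7. Longest linear sequence: 7 (1 → 3 → 6 → 8 → 9 → 10 → 12 → 14); 4 enters at step 2.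

Step 3 is the most likely to fail. MeOH may add at C8a, para to the phenol and bearing the ring oxygen, rather than at C5, which would give a p-quinol-type ketal or ring-opened quinone. The fallback fixes the C5 oxygen before the chromone is built. It sets out from 4: Ag2O (Et2O, Na2SO4) oxidises it to 2-acetylcyclohexa-2,5-diene-1,4-dione F1. MeOH with cat. ZnCl2 adds at the ring carbon next to the acetyl group (the doubly activated Michael position) and, after Na2S2O4 work-up, gives 1-(3,6-dihydroxy-2-methoxyphenyl)ethanone F2. The Claisen condensation and cyclodehydration of step 2 with 3 then run through 1-(3,6-dihydroxy-2-methoxyphenyl)-5-[4-methoxy-3-(methoxymethoxy)phenyl]pentane-1,3-dione F3 and come back to the route at 7, now isolated. One equivalent of PhI(OAc)2 in MeOH adds ipso to the 5-OMe group (the established 2-methoxyphenol → o-quinone monoketal reaction) and gives 8.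

Step 6 is the second risk. The α-hydroxy ketone 12 carries a β-hydroxyl and can dehydrate in acid to a catechol-type chromone, and the ketal may hydrolyse more slowly than the epoxide opens. The fallback changes the order so that the C–Cl bond is made last, on a diol epoxide. It sets out from 10: chloride-free ketal hydrolysis (aq. oxalic acid on SiO2, CH2Cl2, 0 °C) gives (6R,7S,8S)-7,8-epoxy-6-hydroxy-2-R-7,8-dihydro-4H-chromene-4,5(6H)-dione F4. NaBH4 with CeCl3·7H2O (MeOH, −78 °C) adds hydride anti to the cis oxirane and 6-OH and gives (5S,6S,7S,8S)-7,8-epoxy-5,6-dihydroxy-2-R-5,6,7,8-tetrahydro-4H-chromen-4-one F5. HCl in Et2O at −20 °C opens F5 at C8 with inversion, and the route is rejoined at 13, which goes through the acid treatment of step 7.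

Step 7 is the third risk. Facial selectivity at C5 rests on conformational arguments, and the lithium alkoxide of the chlorohydrin could close back to the epoxide. The fallback adds a temporary tether that blocks one face and leaves no free hydroxyl. It sets out from 12: t-Bu2Si(OTf)2 and 2,6-lutidine (CH2Cl2, 0 °C) give (6R,7S,8R)-8-chloro-6,7-[(di-tert-butylsilanediyl)bis(oxy)]-2-R-7,8-dihydro-4H-chromene-4,5(6H)-dione F6. NaBH4 with CeCl3·7H2O (MeOH, −78 °C) can reach C5=O only from the face opposite the cis-fused dioxasilolane and gives (5S,6S,7S,8R)-8-chloro-6,7-[(di-tert-butylsilanediyl)bis(oxy)]-5-hydroxy-2-R-5,6,7,8-tetrahydro-4H-chromen-4-one F7. HF·pyridine (THF, 0 °C) removes the silylene, and the route is rejoined at 13.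

**Further compounds**
F1 | step 3 | 2-acetylcyclohexa-2,5-diene-1,4-dione | CC(=O)C1=CC(=O)C=CC1=O
F2 | step 3 | 1-(3,6-dihydroxy-2-methoxyphenyl)ethanone | COc1c(O)ccc(O)c1C(C)=O
F3 | step 3 | 1-(3,6-dihydroxy-2-methoxyphenyl)-5-[4-methoxy-3-(methoxymethoxy)phenyl]pentane-1,3-dione | COCOc1cc(CCC(=O)CC(=O)c2c(O)ccc(O)c2OC)ccc1OC
F4 | step 6 | (6R,7S,8S)-7,8-epoxy-6-hydroxy-2-{2-[4-methoxy-3-(methoxymethoxy)phenyl]ethyl}-7,8-dihydro-4H-chromene-4,5(6H)-dione | COCOc1cc(CCc2cc(=O)c3c(o2)[C@H]4O[C@H]4[C@@H](O)C3=O)ccc1OC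
F5 | step 6 | (5S,6S,7S,8S)-7,8-epoxy-5,6-dihydroxy-2-{2-[4-methoxy-3-(methoxymethoxy)phenyl]ethyl}-5,6,7,8-tetrahydro-4H-chromen-4-one | COCOc1cc(CCc2cc(=O)c3c(o2)[C@H]4O[C@H]4[C@@H](O)[C@H]3O)ccc1OC
F6 | step 7 | (6R,7S,8R)-8-chloro-6,7-[(di-tert-butylsilanediyl)bis(oxy)]-2-{2-[4-methoxy-3-(methoxymethoxy)phenyl]ethyl}-7,8-dihydro-4H-chromene-4,5(6H)-dione | COCOc1cc(CCc2cc(=O)c3c(o2)[C@H](Cl)[C@H]4O[Si](C(C)(C)C)(C(C)(C)C)O[C@H]4C3=O)ccc1OC
F7 | step 7 | (5S,6S,7S,8R)-8-chloro-6,7-[(di-tert-butylsilanediyl)bis(oxy)]-5-hydroxy-2-{2-[4-methoxy-3-(methoxymethoxy)phenyl]ethyl}-5,6,7,8-tetrahydro-4H-chromen-4-one | COCOc1cc(CCc2cc(=O)c3c(o2)[C@H](Cl)[C@H]4O[Si](C(C)(C)C)(C(C)(C)C)O[C@H]4[C@H]3O)ccc1OC
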